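The numbers in the tables come from a simulation with constants of no real substance.

The number I carry to this flask is a slope on logarithmic axes, the decades of highest target reading gained per decade of precatalyst charged per volume, and I read it from the two earlier runs, in which the substrate rises along with the precatalyst at the same loading.

| setting | Sunday's | Monday's | flask |
|---|---|---|---|
| substrate | 0.29 M | 0.44 M | 0.59 M |
| precatalyst | 10 mol% | 10 mol% | 10 mol% |
| remark | run made earlier | run made earlier |  |
| time |  |  | 15 d |

| run | time / d | target / % | substrate / % |
|---|---|---|---|
| Sunday's | 0.208 | 5.4 | 5.3 |
| Sunday's | 0.833 | 9.9 | 2.1 |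
| Sunday's | 3.00 | 4.6 | 1.1 |
| Sunday's | 12.0 | 0.2 | 0.4 |
| Monday's | 0.208 | 6.8 | 5.2 |
| Monday's | 0.833 | 10.4 | 1.5 |
| Monday's | 3.00 | 4.3 | 1.6 |
| Monday's | 12.0 | 0 | 0 |

(each reading ± 0.5 percentage points)

- target is meant together with its crystals
- solid, in amounts per volume of the solution: crystals
- steps thought possible: substrate + catalyst <-> target + catalyst; precatalyst -> catalyst; target -> over-reaction product; crystals <-> target; isomer of the product <-> substrate; target <-> isomer of the product

- when, up to 15 d, the flask holds most target
- the amount of target, in percent of the substrate charged, at that time

From Sunday's run to Monday's the precatalyst charged rises by 0.181 of a decade, while the target reading at 0.833 d, which stands above its neighbours in Sunday's run and in Monday's, rises by 0.0214 of a decade. The ratio is 0.118, which I call the gain exponent, and it means that each decade of charge at this loading lifts the highest reading, as a fraction of the substrate charged, by that part of a decade, but the two readings part by 0.5 percentage points against a scatter of 0.5 points, so it is a rough reading. Carried from Monday's run, it gives me 10.8% for this flask. But one number speaks of height and not of time: at 0.208 d the slope of the readings is 0.553, steeper than the gain exponent, so the early reading answers to the charge more than the highest reading does, and for this flask I commit to a time a little before 0.833 d.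

The forecast says 11.3% at 0.65 d, and adds that “crystallisation could occur, protecting target and pushing the peak later and higher”.

The flask gives 10.8% at 0.771 d, later than the forecast's time.

    substrate + catalyst ⇌ target + catalyst, rate k1*[substrate]*[catalyst] forward; the back reaction follows from the equilibrium constant (K = 26.2, k = 9.74 M⁻¹ h⁻¹)
    precatalyst → catalyst (k = 0.0387 h⁻¹)
    target → over-reaction product (k = 0.130 h⁻¹)
    crystals ⇌ target, rate k4*(cs4 - [target]) while solid is left; crystals form when [target] > cs4 (solubility = 0.190 M, k = 2.53 h⁻¹)
    isomer of the product ⇌ substrate (k = 0.0259 h⁻¹)
    target ⇌ isomer of the product (K = 1.04, k = 0.0174 h⁻¹)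

The gain exponent gave 10.8% for this flask, against the 10.8% it holds. Carried from Sunday's run to a neighbouring flask, like this one but with 4 mol% of precatalyst, it gives 9.66%, and that flask reaches 9.60%. One proven part of why the peak stays so low in this flask is the conversion of target into over-reaction product: the same flask without that step reaches 65.3% instead of 10.8%.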